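**Retrosynthetic overview**

1. The 2-(1-formylvinyl) group of target 15 is an oxidised isopropenyl group, so 15 goes back to diester 14 by allylic (Riley) oxidation, placed last because the enal tolerates neither hydride nor base.
2. Diester 14 goes back to keto alcohol 9 by isovalerylation of the C3 hydroxyl, catalyst-controlled reduction of the 5-acetyl group to the (R)-carbinol and esterification with (R)-2-methylbutanoic acid.
3. The strategy rests on C2 of the dihydrofuran ring being bonded to both O1 and C3. C2, with its isopropenyl group, is therefore inserted as a one-carbon ylide unit between the phenol oxygen and the formyl carbon of 5-acetylsalicylaldehyde 6, a (4+1) annulation that forms C2–C3 and then O1–C2.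
4. The one-carbon unit is delivered by S-methallyl thiolanium salt 5, made from (2S,5S)-hexane-2,5-diol through the dimesylate, sodium sulfide (double inversion) and methallyl bromide.
5. Ring order: the benzene ring is purchased; the dihydrofuran ring O1–C2–C3–C3a–C7a is the only ring formed (step 4).

Key step: step 4

Assumption: the (2R,5R)-thiolanium ylide is taken to attack the aldehyde of 6 with the facial sense it shows toward simple aromatic aldehydes, which leads to the (3S) carbinol carbon; the configuration of 9 is to be verified (MTPA esters) before the route continues, and the enantiomeric diol would enter step 1 if the sense proves opposite.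

**Route**

Step 1
Reactants: 1 (2S,5S)-hexane-2,5-diol
Product: 2 (2S,5S)-hexane-2,5-diyl dimethanesulfonate
Conditions: MsCl (2.4 equiv), Et3N (3 equiv), CH2Cl2, −20 → 0 °C
Reagents that add atoms: methanesulfonyl chloride CS(=O)(=O)Cl
Why: Mesylation of both secondary hydroxyls takes place at oxygen only, so the two C–O bonds and both (S) centres remain untouched (alcohol sulfonylation).

Step 2
Reactants: 2 (2S,5S)-hexane-2,5-diyl dimethanesulfonate
Product: 3 (2R,5R)-2,5-dimethylthiolane
Conditions: Na2S·9H2O (1.3 equiv), DMSO, rt, 16 h; pentane extraction, distillation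
Reagents that add atoms: sodium sulfide [Na+].[Na+].[S-2]
Why: Double SN2 thioetherification (intermolecular displacement, then 5-exo-tet closure) inverts both centres and should turn the (S,S)-dimesylate into the C2-symmetric (R,R)-thiolane.

Step 3
Reactants: 3 (2R,5R)-2,5-dimethylthiolane; 4 3-bromo-2-methylprop-1-ene (methallyl bromide)
Product: 5 (2R,5R)-2,5-dimethyl-1-(2-methylprop-2-en-1-yl)thiolan-1-ium bromide
Conditions: 4 (3 equiv), neat, rt, dark, 72 h; Et2O trituration
Reagents that add atoms: none
Why: S-Alkylation by the reactive allylic bromide (Menshutkin-type sulfonium salt formation) should give a single sulfonium stereoisomer because the two sulfur lone pairs of the C2-symmetric thiolane are equivalent, and separation of the salt from the neat mixture protects it from dealkylation by bromide.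

Step 4
Reactants: 6 5-acetyl-2-hydroxybenzaldehyde (5-acetylsalicylaldehyde); 5 (2R,5R)-2,5-dimethyl-1-(2-methylprop-2-en-1-yl)thiolan-1-ium bromide
Product: 9 1-[(2R,3S)-3-hydroxy-2-(prop-1-en-2-yl)-2,3-dihydro-1-benzofuran-5-yl]ethan-1-one, via sulfonium ylide 7 (not isolated), via trans-vinyl epoxide phenoxide 8 (not isolated)
Conditions: 5 (1.2 equiv), NaOH (2.3 equiv), t-BuOH/H2O 9:1, 0 °C → rt, then 40 °C until 8 is consumed; aq. NH4Cl
Reagents that add atoms: none
Why: Hydroxide converts 6 into its phenoxide and 5 into the allylic ylide 7, whose α-carbon adds to the aldehyde (C2–C3 bond) to give the anti betaine, which closes by 3-exo-tet displacement of the thiolane to the trans-vinyl epoxide 8. The neighbouring phenoxide then attacks the allylic epoxide carbon with inversion (O1–C2 bond), a formally 5-endo-tet epoxide opening made accessible by the isopropenyl π-system, which stabilises the loosened SN2 transition state at that carbon; this closes the dihydrofuran ring, the only ring formed. The closest known reactions are the Corey–Chaykovsky-type (4+1) annulation of sulfur ylides with salicylaldehydes to 2,3-dihydrobenzofuran-3-ols and the asymmetric epoxidation of aromatic aldehydes by methallyl ylides of C2-symmetric 2,5-dimethylthiolane. C3 is set by the face of the aldehyde that the ylide attacks, which the C2-symmetric thiolanium controls (one sulfonium stereoisomer, one ylide face shielded by a ring methyl); C2 is set relative to C3 because the partly reversible betaine formation of this semi-stabilised ylide funnels into the trans epoxide, and the single inversion on ring closure then gives the 2,3-trans ring. The step needs the aldehyde to react in preference to the acetyl group and the α- rather than the γ-carbon of the ylide to bond: the aldehyde is intrinsically the better electrophile while the ketone sits para to the phenoxide and is deactivated as a vinylogous carboxylate, and α-attack is the normal course of sulfonium allylides on aldehydes.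

Step 5
Reactants: 9 1-[(2R,3S)-3-hydroxy-2-(prop-1-en-2-yl)-2,3-dihydro-1-benzofuran-5-yl]ethan-1-one; 10 3-methylbutanoic anhydride
Product: 11 (2R,3S)-5-acetyl-2-(prop-1-en-2-yl)-2,3-dihydro-1-benzofuran-3-yl 3-methylbutanoate
Conditions: 10 (1.5 equiv), Et3N (2 equiv), DMAP (0.1 equiv), CH2Cl2, 0 °C
Reagents that add atoms: none
Why: DMAP-catalysed acyl transfer to the secondary benzylic hydroxyl touches neither C2 nor C3, and loss of the ester toward the benzofuran should not intervene at 0 °C because H-2 lies syn to the C3 oxygen in the trans isomer, which disfavours anti-periplanar E2 elimination.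

Step 6
Reactants: 11 (2R,3S)-5-acetyl-2-(prop-1-en-2-yl)-2,3-dihydro-1-benzofuran-3-yl 3-methylbutanoate
Product: 12 (2R,3S)-5-[(1R)-1-hydroxyethyl]-2-(prop-1-en-2-yl)-2,3-dihydro-1-benzofuran-3-yl 3-methylbutanoate
Conditions: (S)-Me-CBS (0.2 equiv), catecholborane (2 equiv), toluene, −78 → −40 °C; MeOH, then pH 7 buffer
Reagents that add atoms: none
Why: Corey–Bakshi–Shibata reduction, in which the (S)-oxazaborolidine binds the ketone oxygen anti to the aryl group and delivers hydride to the Si face, should set the (R)-carbinol under catalyst control, while catecholborane at low temperature leaves the 1,1-disubstituted alkene and the ester alone.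

Step 7
Reactants: 12 (2R,3S)-5-[(1R)-1-hydroxyethyl]-2-(prop-1-en-2-yl)-2,3-dihydro-1-benzofuran-3-yl 3-methylbutanoate; 13 (R)-2-methylbutanoic acid
Product: 14 (1R)-1-[(2R,3S)-3-[(3-methylbutanoyl)oxy]-2-(prop-1-en-2-yl)-2,3-dihydro-1-benzofuran-5-yl]ethyl (2R)-2-methylbutanoate
Conditions: 13 (1.3 equiv), DCC (1.3 equiv), DMAP (0.1 equiv), CH2Cl2, 0 °C → rt
Reagents that add atoms: none
Why: Steglich esterification acylates the hydroxyl oxygen without breaking the benzylic C–O bond, so the (R)-carbinol is retained, and the α-centre of this simple α-alkyl acid is not expected to epimerise with catalytic DMAP at 0 °C.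

Step 8
Reactants: 14 (1R)-1-[(2R,3S)-3-[(3-methylbutanoyl)oxy]-2-(prop-1-en-2-yl)-2,3-dihydro-1-benzofuran-5-yl]ethyl (2R)-2-methylbutanoate
Product: 15 (1R)-1-[(2R,3S)-3-[(3-methylbutanoyl)oxy]-2-(3-oxoprop-1-en-2-yl)-2,3-dihydro-1-benzofuran-5-yl]ethyl (2R)-2-methylbutanoate (CNP0154159.1)
Conditions: SeO2 (1.5 equiv), 1,4-dioxane/H2O 50:1, 80 °C
Reagents that add atoms: selenium dioxide O=[Se]=O
Why: Riley oxidation, an ene reaction of SeO2 at the terminal CH2 with hydrogen abstraction from the methyl group followed by [2,3]-sigmatropic shift and further oxidation of the primary allylic alcohol stage, should give the 2-substituted acrolein, the methyl reacting in preference to the oxygen-bearing C2 methine and no stereocentre being touched.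

**Compound list**

1 | (2S,5S)-hexane-2,5-diol | C[C@H](O)CC[C@H](C)O | starting material
2 | (2S,5S)-hexane-2,5-diyl dimethanesulfonate | C[C@H](OS(C)(=O)=O)CC[C@H](C)OS(C)(=O)=O | intermediate
3 | (2R,5R)-2,5-dimethylthiolane | C[C@@H]1CC[C@@H](C)S1 | intermediate
4 | 3-bromo-2-methylprop-1-ene (methallyl bromide) | C=C(C)CBr | starting material
5 | (2R,5R)-2,5-dimethyl-1-(2-methylprop-2-en-1-yl)thiolan-1-ium bromide | C=C(C)C[S+]1[C@H](C)CC[C@H]1C.[Br-] | intermediate
6 | 5-acetyl-2-hydroxybenzaldehyde (5-acetylsalicylaldehyde) | CC(=O)c1ccc(O)c(C=O)c1 | starting material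
7 | (2R,5R)-2,5-dimethylthiolan-1-ium 2-methylallylide (sulfonium ylide) | C=C(C)[CH-][S+]1[C@H](C)CC[C@H]1C | intermediate
8 | sodium 4-acetyl-2-[(2S,3S)-3-(prop-1-en-2-yl)oxiran-2-yl]phenolate (trans-vinyl epoxide phenoxide) | CC(=O)c1ccc([O-])c(c1)[C@@H]2O[C@H]2C(C)=C.[Na+] | intermediate
9 | 1-[(2R,3S)-3-hydroxy-2-(prop-1-en-2-yl)-2,3-dihydro-1-benzofuran-5-yl]ethan-1-one | C=C(C)[C@H]1Oc2ccc(C(C)=O)cc2[C@@H]1O | intermediate
10 | 3-methylbutanoic anhydride | CC(C)CC(=O)OC(=O)CC(C)C | starting material
11 | (2R,3S)-5-acetyl-2-(prop-1-en-2-yl)-2,3-dihydro-1-benzofuran-3-yl 3-methylbutanoate | C=C(C)[C@H]1Oc2ccc(C(C)=O)cc2[C@@H]1OC(=O)CC(C)C | intermediate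
12 | (2R,3S)-5-[(1R)-1-hydroxyethyl]-2-(prop-1-en-2-yl)-2,3-dihydro-1-benzofuran-3-yl 3-methylbutanoate | C=C(C)[C@H]1Oc2ccc([C@@H](C)O)cc2[C@@H]1OC(=O)CC(C)C | intermediate
13 | (R)-2-methylbutanoic acid | CC[C@@H](C)C(=O)O | starting material
14 | (1R)-1-[(2R,3S)-3-[(3-methylbutanoyl)oxy]-2-(prop-1-en-2-yl)-2,3-dihydro-1-benzofuran-5-yl]ethyl (2R)-2-methylbutanoate | C=C(C)[C@H]1Oc2ccc([C@@H](C)OC(=O)[C@H](C)CC)cc2[C@@H]1OC(=O)CC(C)C | intermediate
15 | (1R)-1-[(2R,3S)-3-[(3-methylbutanoyl)oxy]-2-(3-oxoprop-1-en-2-yl)-2,3-dihydro-1-benzofuran-5-yl]ethyl (2R)-2-methylbutanoate | C=C(C=O)[C@H]1Oc2ccc([C@@H](C)OC(=O)[C@H](C)CC)cc2[C@@H]1OC(=O)CC(C)C | target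

**Step count**

Total step count: 8.
Longest linear sequence: 8 steps (1 → 2 → 3 → 5 → 9 → 11 → 12 → 14 → 15); 5 steps from aldehyde 6.

**Steps most likely to fail**

Step 4 (key step). The doubly charged betaine may partition between oxirane closure and direct displacement of the sulfonium group by the phenoxide (a single inversion, leading to the cis ring). Addition to the phenoxide-deactivated aldehyde may also be slow enough for aldol-type self-condensation through the acetyl group or SN2′ opening of the epoxide to compete. Facial control by the thiolanium may fall short on a salicylaldehyde phenoxide. The fallback sets out from 6 and comes back at 9. The phenol is silylated (TIPSCl, imidazole, DMF) to 5-acetyl-2-(triisopropylsilyloxy)benzaldehyde F1. Ylide 7, pre-formed from 5 with KHMDS in THF at −78 °C, then epoxidises F1 in an asymmetric Corey–Chaykovsky reaction of an ordinary, non-deactivated aromatic aldehyde. This should give the trans-vinyl epoxide 1-{3-[(2S,3S)-3-(prop-1-en-2-yl)oxiran-2-yl]-4-(triisopropylsilyloxy)phenyl}ethan-1-one F2, which can be purified and its enantiomeric purity checked. TBAF in THF at 0 °C then releases the phenoxide, which opens the epoxide at the allylic carbon and gives 9. The bulky silyl group is chosen to suppress O-to-O silyl migration in the betaine.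

Step 8. At the temperature needed, selenous acid may promote ionisation of the two benzylic esters (elimination toward the benzofuran or a styrene, epimerisation at the side-chain carbinol), and the oxidation may stall at the allylic alcohol stage. The fallback sets out from 14 and comes back at 15. Ene-type allylic chlorination (NCS, catalytic PhSeCl, CH2Cl2, rt) should give the allylic chloride (1R)-1-[(2R,3S)-2-(3-chloroprop-1-en-2-yl)-3-[(3-methylbutanoyl)oxy]-2,3-dihydro-1-benzofuran-5-yl]ethyl (2R)-2-methylbutanoate F3. Oxidation of F3 with N-methylmorpholine N-oxide in MeCN at rt (the N-oxide variant of the Kornblum oxidation) then gives enal 15 under neutral conditions.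

Step 6. The boron hydride may hydroborate the isopropenyl group or attack the ester, and facial selectivity may be incomplete on this electron-rich aryl ketone, which would leave a C-1′ epimer that is hard to remove. The fallback sets out from 11 and comes back at 12. A Noyori asymmetric transfer hydrogenation (RuCl[(R,R)-TsDPEN](p-cymene), HCO2H/Et3N 5:2, rt) uses a metal–ligand bifunctional hydride transfer that cannot hydroborate the alkene and should give the (R)-carbinol 12 directly. This way forms no new compound (F0).

**Further compounds**

F1 | step 4 | 5-acetyl-2-(triisopropylsilyloxy)benzaldehyde | CC(=O)c1ccc(O[Si](C(C)C)(C(C)C)C(C)C)c(C=O)c1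
F2 | step 4 | 1-{3-[(2S,3S)-3-(prop-1-en-2-yl)oxiran-2-yl]-4-(triisopropylsilyloxy)phenyl}ethan-1-one | CC(=O)c1ccc(O[Si](C(C)C)(C(C)C)C(C)C)c(c1)[C@@H]2O[C@H]2C(C)=C
F3 | step 8 | (1R)-1-[(2R,3S)-2-(3-chloroprop-1-en-2-yl)-3-[(3-methylbutanoyl)oxy]-2,3-dihydro-1-benzofuran-5-yl]ethyl (2R)-2-methylbutanoate | C=C(CCl)[C@H]1Oc2ccc([C@@H](C)OC(=O)[C@H](C)CC)cc2[C@@H]1OC(=O)CC(C)C
F0 | step 6 | none | none
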